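## Retrosynthetic overview

- The route rests on ring C of the naphthol (C1', C2', C3', C4', C4a', C8a'). C1' (hydroxyl carbon) and C4' are the ester carbon and the methyl carbon of methyl 2-methoxy-6-methylbenzoate, so the C1' hydroxyl and the C8' methoxy group arrive already differentiated, and the crowded C4–C2' bond is never made by a coupling.
- Disconnections in ring C: C4'–C3' (Michael addition of the lithiated toluate to the CH2 end of a 1-(tetralinyl)vinyl phenyl sulfone) and C2'–C1' (acylation of the resulting sulfonyl carbanion by the ester). Loss of benzenesulfinate then aromatises the ring.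
- The vinyl sulfone is the Mannich methylenation product of a (tetralinyl)methyl phenyl sulfone. That sulfone comes from 8-methoxy-1-tetralone and lithiated methyl phenyl sulfone by addition, dehydration, asymmetric hydrogenation (C4), benzylic oxidation, catalyst-controlled reduction (C1) and silylation.
- Ring order: rings A and B are bought as the tetralone, ring D comes with the toluate, and ring C is the only ring formed (step 9). Desilylation ends the route.

Key step: step 9

Locants: the tetralin is numbered as in the target (C1 carbinol carbon, C4 branch carbon, C5 methoxy carbon); the naphthol carries primed locants (C1' hydroxyl carbon, C2' joined to C4, C8' methoxy carbon). The target is (1S,4R), trans.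

Assumption: 8-methoxy-1-tetralone (2) is purchased, and the (S)-ligand written in step 3 is the one taken to give (S)-5; its mirror image is used if the first run shows the opposite sense.

## Route

Step 1
Reactants: 1 methyl phenyl sulfone; 2 8-methoxy-3,4-dihydronaphthalen-1(2H)-one (8-methoxy-1-tetralone)
Product: 3 8-methoxy-1-[(phenylsulfonyl)methyl]-1,2,3,4-tetrahydronaphthalen-1-ol (racemic)
Conditions: 1, n-BuLi, THF, −78 °C; then 2, −78 °C, cold quench
Reagents that add atoms: none
Why: 1,2-Addition of an α-sulfonyl carbanion to a ketone, with lithium held between the carbonyl and the peri methoxy oxygen and a cold quench to stop retro-addition; the new carbinol centre is racemic and is removed in step 2.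

Step 2
Reactants: 3 8-methoxy-1-[(phenylsulfonyl)methyl]-1,2,3,4-tetrahydronaphthalen-1-ol
Product: 4 5-methoxy-4-[(phenylsulfonyl)methyl]-1,2-dihydronaphthalene
Conditions: TsOH·H2O (cat.), toluene, reflux, Dean–Stark
Reagents that add atoms: none
Why: Acid-catalysed E1 dehydration through a tertiary benzylic cation that the ortho methoxy group stabilises, run under equilibrating conditions so that the endocyclic styrene-type alkene (an allyl sulfone) is formed and not the exocyclic vinyl sulfone, which would clash with the peri methoxy group.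

Step 3
Reactants: 4 5-methoxy-4-[(phenylsulfonyl)methyl]-1,2-dihydronaphthalene
Product: 5 (S)-8-methoxy-1-[(phenylsulfonyl)methyl]-1,2,3,4-tetrahydronaphthalene (4S in target numbering)
Conditions: [Ir(cod)((S)-t-Bu-PHOX)]B[3,5-(CF3)2C6H3]4 (1–2 mol %), H2 (50 bar), CH2Cl2, rt
Reagents that add atoms: none
Why: Iridium-catalysed asymmetric hydrogenation of a cyclic trisubstituted aryl alkene (1-substituted 3,4-dihydronaphthalene class) with a chiral P,N ligand, whose pocket chooses the alkene face and thereby sets C4 as S; the sulfone is inert.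

Step 4
Reactants: 5 (S)-8-methoxy-1-[(phenylsulfonyl)methyl]-1,2,3,4-tetrahydronaphthalene
Product: 6 (S)-5-methoxy-4-[(phenylsulfonyl)methyl]-3,4-dihydronaphthalen-1(2H)-one
Conditions: CrO3, AcOH/H2O, 0 °C → rt
Reagents that add atoms: chromium trioxide, O=[Cr](=O)=O
Why: Benzylic C–H oxidation by hexavalent chromium, the usual way from 1-substituted tetralins to 4-substituted 1-tetralones, takes the C1 methylene because the tertiary C4–H is crowded by the peri methoxy group, lies near the arene plane and is deactivated by the β-sulfonyl group, so the C4 centre is untouched.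

Step 5
Reactants: 6 (S)-5-methoxy-4-[(phenylsulfonyl)methyl]-3,4-dihydronaphthalen-1(2H)-one
Product: 7 (1S,4S)-5-methoxy-4-[(phenylsulfonyl)methyl]-1,2,3,4-tetrahydronaphthalen-1-ol (trans)
Conditions: RuCl[(S,S)-TsDPEN](p-cymene) (1 mol %), HCO2H/Et3N (5:2), 30 °C
Reagents that add atoms: none
Why: Noyori asymmetric transfer hydrogenation of an aryl ketone under catalyst control: the (S,S)-catalyst, which gives (S)-carbinols from 1-tetralones, sets C1 as S whatever the remote C4 centre is, which means the trans isomer here, and the weakly acidic medium leaves the β-sulfonyl C4–H alone.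

Step 6
Reactants: 7 (1S,4S)-5-methoxy-4-[(phenylsulfonyl)methyl]-1,2,3,4-tetrahydronaphthalen-1-ol
Product: 8 {[(1S,4S)-5-methoxy-4-[(phenylsulfonyl)methyl]-1,2,3,4-tetrahydronaphthalen-1-yl]oxy}triisopropylsilane
Conditions: i-Pr3SiOTf, 2,6-lutidine, CH2Cl2, 0 °C
Reagents that add atoms: triisopropylsilyl trifluoromethanesulfonate, CC(C)[Si](C(C)C)(C(C)C)OS(=O)(=O)C(F)(F)F
Why: Silylation of a secondary benzylic alcohol with a silyl triflate and a hindered pyridine base gives an ether that withstands the organolithium and alkoxide bases of steps 7 to 9.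

Step 7
Reactants: 8 {[(1S,4S)-5-methoxy-4-[(phenylsulfonyl)methyl]-1,2,3,4-tetrahydronaphthalen-1-yl]oxy}triisopropylsilane
Product: 9 2-[(1S,4S)-8-methoxy-4-(triisopropylsilyloxy)-1,2,3,4-tetrahydronaphthalen-1-yl]-N,N-dimethyl-2-(phenylsulfonyl)ethan-1-amine (both configurations at the sulfonyl carbon)
Conditions: n-BuLi, THF, −78 °C; then CH2=NMe2+ I−, −78 °C → rt
Reagents that add atoms: N,N-dimethylmethyleneiminium iodide, C=[N+](C)C.[I-]
Why: α-Lithiation of the sulfone followed by Mannich aminomethylation with a preformed iminium salt; only the CH2 beside sulfur is acidic enough for n-BuLi at −78 °C, and the new centre at that carbon disappears in step 8.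

Step 8
Reactants: 9 2-[(1S,4S)-8-methoxy-4-(triisopropylsilyloxy)-1,2,3,4-tetrahydronaphthalen-1-yl]-N,N-dimethyl-2-(phenylsulfonyl)ethan-1-amine
Product: 11 phenyl 1-[(1S,4S)-8-methoxy-4-(triisopropylsilyloxy)-1,2,3,4-tetrahydronaphthalen-1-yl]vinyl sulfone, via ammonium iodide 10 (not isolated)
Conditions: MeI, MeCN, rt; then K2CO3, rt
Reagents that add atoms: none
Why: Quaternisation of the amine and Hofmann-type β-elimination (E1cB through the α-sulfonyl carbanion) of trimethylamine gives the 1,1-disubstituted vinyl sulfone, and the weak carbonate base does not remove the allylic, benzylic C4–H.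

Step 9
Reactants: 11 phenyl 1-[(1S,4S)-8-methoxy-4-(triisopropylsilyloxy)-1,2,3,4-tetrahydronaphthalen-1-yl]vinyl sulfone; 12 methyl 2-methoxy-6-methylbenzoate
Product: 14 8-methoxy-2-[(1R,4S)-8-methoxy-4-(triisopropylsilyloxy)-1,2,3,4-tetrahydronaphthalen-1-yl]naphthalen-1-ol, via keto sulfone 13 (not isolated)
Conditions: 12 (2 equiv), LiN(i-Pr)2 (1.9 equiv), THF, −78 °C; slow addition of 11, −78 → 0 °C; then t-BuOH, t-BuOK, 0 → 40 °C
Reagents that add atoms: none
Why: Proposed new method: the benzylic lithium compound from 12 adds in a Michael reaction to the open CH2 terminus of 11 (bond C4'–C3'), the tertiary α-sulfonyl carbanion so formed attacks the neighbouring ester (bond C2'–C1') with loss of methoxide to give 13, and t-BuOK then takes a C3' proton with E2 loss of benzenesulfinate, after which the 4H-naphthalen-1-one enolises to the naphthol. The closest known reactions are the Staunton–Weinreb annulation of lithiated ortho-toluates with enones and unsaturated lactones, the acylation of sulfonyl carbanions by esters, and Hauser-type sulfone annulations that aromatise by loss of sulfinate; new here are a vinyl sulfone as the only acceptor and sulfinate loss from the carbon next to the ketone. Ring C closes by a 6-exo-trig Dieckmann-type acyl substitution, and regiochemistry follows from polarity, since the toluate methyl carbon can only become C4' and the ester carbon C1'. No lasting stereocentre is made (the quaternary C2' of 13 is lost on elimination), and C1 and C4 of the tetralin are spectators. The step needs conjugate addition to be faster than removal of the allylic, benzylic C4–H of 11, which the unhindered CH2 terminus, the peri methoxy group that shields this hydrogen, complete metalation of 12 with a slight deficit of amide at −78 °C and slow addition of 11 should secure. The E2 step must take the ring C3'–H and not the buried tetralin C4–H, which the bulky alkoxide favours, and once the vinyl sulfone is consumed the C4–H is no longer acidic.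

Step 10
Reactants: 14 8-methoxy-2-[(1R,4S)-8-methoxy-4-(triisopropylsilyloxy)-1,2,3,4-tetrahydronaphthalen-1-yl]naphthalen-1-ol
Product: 15 (1S,4R)-4-(1-hydroxy-8-methoxynaphthalen-2-yl)-5-methoxy-1,2,3,4-tetrahydronaphthalen-1-ol
Conditions: Bu4NF, THF, rt
Reagents that add atoms: none
Why: Fluoride-induced cleavage of the silyl ether sets the C1 alcohol free without acid, which the ionisable benzylic carbinol would not tolerate, and touches neither the naphthol nor the stereocentres.

## Compound list

1 | methyl phenyl sulfone | CS(=O)(=O)c1ccccc1 | starting material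
2 | 8-methoxy-3,4-dihydronaphthalen-1(2H)-one | COc1cccc2c1C(=O)CCC2 | starting material
3 | 8-methoxy-1-[(phenylsulfonyl)methyl]-1,2,3,4-tetrahydronaphthalen-1-ol (racemic) | COc1cccc2c1C(O)(CS(=O)(=O)c1ccccc1)CCC2 | intermediate
4 | 5-methoxy-4-[(phenylsulfonyl)methyl]-1,2-dihydronaphthalene | COc1cccc2c1C(CS(=O)(=O)c1ccccc1)=CCC2 | intermediate
5 | (S)-8-methoxy-1-[(phenylsulfonyl)methyl]-1,2,3,4-tetrahydronaphthalene | COc1cccc2c1[C@@H](CS(=O)(=O)c1ccccc1)CCC2 | intermediate
6 | (S)-5-methoxy-4-[(phenylsulfonyl)methyl]-3,4-dihydronaphthalen-1(2H)-one | COc1cccc2c1[C@@H](CS(=O)(=O)c1ccccc1)CCC2=O | intermediate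
7 | (1S,4S)-5-methoxy-4-[(phenylsulfonyl)methyl]-1,2,3,4-tetrahydronaphthalen-1-ol | COc1cccc2c1[C@@H](CS(=O)(=O)c1ccccc1)CC[C@@H]2O | intermediate
8 | {[(1S,4S)-5-methoxy-4-[(phenylsulfonyl)methyl]-1,2,3,4-tetrahydronaphthalen-1-yl]oxy}triisopropylsilane | COc1cccc2c1[C@@H](CS(=O)(=O)c1ccccc1)CC[C@@H]2O[Si](C(C)C)(C(C)C)C(C)C | intermediate
9 | 2-[(1S,4S)-8-methoxy-4-(triisopropylsilyloxy)-1,2,3,4-tetrahydronaphthalen-1-yl]-N,N-dimethyl-2-(phenylsulfonyl)ethan-1-amine (both configurations at the sulfonyl carbon) | COc1cccc2c1[C@@H](C(CN(C)C)S(=O)(=O)c1ccccc1)CC[C@@H]2O[Si](C(C)C)(C(C)C)C(C)C | intermediate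
10 | 2-[(1S,4S)-8-methoxy-4-(triisopropylsilyloxy)-1,2,3,4-tetrahydronaphthalen-1-yl]-N,N,N-trimethyl-2-(phenylsulfonyl)ethan-1-aminium iodide | COc1cccc2c1[C@@H](C(C[N+](C)(C)C)S(=O)(=O)c1ccccc1)CC[C@@H]2O[Si](C(C)C)(C(C)C)C(C)C.[I-] | intermediate
11 | phenyl 1-[(1S,4S)-8-methoxy-4-(triisopropylsilyloxy)-1,2,3,4-tetrahydronaphthalen-1-yl]vinyl sulfone | COc1cccc2c1[C@@H](C(=C)S(=O)(=O)c1ccccc1)CC[C@@H]2O[Si](C(C)C)(C(C)C)C(C)C | intermediate
12 | methyl 2-methoxy-6-methylbenzoate | COC(=O)c1c(C)cccc1OC | starting material
13 | 8-methoxy-2-[(1S,4S)-8-methoxy-4-(triisopropylsilyloxy)-1,2,3,4-tetrahydronaphthalen-1-yl]-2-(phenylsulfonyl)-3,4-dihydronaphthalen-1(2H)-one (either configuration at C2') | COc1cccc2c1[C@@H](C1(S(=O)(=O)c3ccccc3)CCc3cccc(OC)c3C1=O)CC[C@@H]2O[Si](C(C)C)(C(C)C)C(C)C | intermediate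
14 | 8-methoxy-2-[(1R,4S)-8-methoxy-4-(triisopropylsilyloxy)-1,2,3,4-tetrahydronaphthalen-1-yl]naphthalen-1-ol | COc1cccc2c1[C@@H](c1ccc3cccc(OC)c3c1O)CC[C@@H]2O[Si](C(C)C)(C(C)C)C(C)C | intermediate
15 | (1S,4R)-4-(1-hydroxy-8-methoxynaphthalen-2-yl)-5-methoxy-1,2,3,4-tetrahydronaphthalen-1-ol | COc1cccc2c1[C@@H](c1ccc3cccc(OC)c3c1O)CC[C@@H]2O | target

## Step count and risks

Total steps: 10. Longest linear sequence: 10 steps, from 1 and 2 to 15; 12 enters at step 9.

**1. Step 9 (proposed new method).** Four processes could defeat it: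
- the C4 proton of 11 is transferred to the toluate anion, which would move the double bond into conjugation with the arene and erase C4;
- the crowded tertiary sulfonyl carbanion fails to close onto the di-ortho-substituted ester, or alkoxide re-opens the non-enolisable keto sulfone;
- E2 loss of sulfinate is slow;
- elimination goes towards the tetralin C4–H.

The fallback uses known reactions only, sets out from 8 and 12 and returns at 14. It forms C2'–C1' and C2'–C3' instead, with no vinyl sulfone and no sulfinate elimination. 12 would be lithiated (LiN(i-Pr)2, THF, −78 °C) and trapped with formaldehyde to give 8-methoxyisochroman-1-one F1 (lateral lithiation, hydroxymethylation, lactonisation). Lithiated 8 (n-BuLi, THF, −78 °C) would be acylated by F1 to give the hydroxy keto sulfone F2; the tetrahedral adduct of the lactone holds until the quench. SmI2 (THF/MeOH, −78 °C) would remove the sulfonyl group to give the hydroxy ketone F3 (reductive desulfonylation of a β-keto sulfone). Dess–Martin oxidation would give the keto aldehyde F4, which DBU should close by intramolecular aldol condensation, dehydration and enolisation to 14.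

**2. Step 3.** Enantioface discrimination may be poor, or turnover slow, because the peri methoxy group crowds the alkene and the sulfonyl oxygens can bind iridium.

The fallback sets out from 4 and returns at 7. Hydrogenation over Pd/C (H2, EtOAc) would give the racemic sulfone F5, and CrO3/AcOH the racemic ketone F6. Transfer hydrogenation of F6 with RuCl[(S,S)-TsDPEN](p-cymene) under the conditions of step 5 should reduce both enantiomers to (1S)-carbinols. The mixture would then hold 7 and its cis (1S,4R) diastereomer F7, to be separated by chromatography. This is a stereodivergent reduction of a racemate, so at most half of the material is used.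

**3. Step 4.** Hydrogen abstraction at the tertiary C4–H, or oxidation of the methoxyarene ring, may compete with attack at the C1 methylene, and over-oxidation is possible.

The fallback builds the ring B ketone by Friedel–Crafts acylation instead of C–H oxidation; it sets out from 1 and returns at 7. Lithiated 1 (n-BuLi, THF, −78 °C, in excess because the first equivalent deprotonates the acid) would add to the ketone of purchased 4-(2-methoxyphenyl)-4-oxobutanoic acid F8, and acidification would close the γ-lactone F9. Hydrogenolysis of its tertiary benzylic C–O bond (H2, Pd/C, AcOH, cat. HClO4) would give the racemic acid F10. P2O5/MeSO3H should cyclise F10 at the only free ortho position to the racemic ketone F6. The Ru reduction and separation described for step 3 would then give 7, with the cis diastereomer F7 set aside.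

## Further compounds

F1 | step 9 | 8-methoxyisochroman-1-one | COc1cccc2c1C(=O)OCC2
F2 | step 9 | 1-[2-(2-hydroxyethyl)-6-methoxyphenyl]-2-[(1S,4S)-8-methoxy-4-(triisopropylsilyloxy)-1,2,3,4-tetrahydronaphthalen-1-yl]-2-(phenylsulfonyl)ethan-1-one (both configurations at the sulfonyl carbon) | COc1cccc2c1[C@@H](C(C(=O)c1c(CCO)cccc1OC)S(=O)(=O)c1ccccc1)CC[C@@H]2O[Si](C(C)C)(C(C)C)C(C)C
F3 | step 9 | 1-[2-(2-hydroxyethyl)-6-methoxyphenyl]-2-[(1R,4S)-8-methoxy-4-(triisopropylsilyloxy)-1,2,3,4-tetrahydronaphthalen-1-yl]ethan-1-one | COc1cccc2c1[C@@H](CC(=O)c1c(CCO)cccc1OC)CC[C@@H]2O[Si](C(C)C)(C(C)C)C(C)C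
F4 | step 9 | 2-(3-methoxy-2-{2-[(1R,4S)-8-methoxy-4-(triisopropylsilyloxy)-1,2,3,4-tetrahydronaphthalen-1-yl]acetyl}phenyl)acetaldehyde | COc1cccc2c1[C@@H](CC(=O)c1c(CC=O)cccc1OC)CC[C@@H]2O[Si](C(C)C)(C(C)C)C(C)C
F5 | step 3 | racemic 8-methoxy-1-[(phenylsulfonyl)methyl]-1,2,3,4-tetrahydronaphthalene | COc1cccc2c1C(CS(=O)(=O)c1ccccc1)CCC2
F6 | step 3 | racemic 5-methoxy-4-[(phenylsulfonyl)methyl]-3,4-dihydronaphthalen-1(2H)-one | COc1cccc2c1C(CS(=O)(=O)c1ccccc1)CCC2=O
F7 | step 3 | (1S,4R)-5-methoxy-4-[(phenylsulfonyl)methyl]-1,2,3,4-tetrahydronaphthalen-1-ol (cis) | COc1cccc2c1[C@H](CS(=O)(=O)c1ccccc1)CC[C@@H]2O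
F8 | step 4 | 4-(2-methoxyphenyl)-4-oxobutanoic acid (purchased) | COc1ccccc1C(=O)CCC(=O)O
F9 | step 4 | racemic 5-(2-methoxyphenyl)-5-[(phenylsulfonyl)methyl]dihydrofuran-2(3H)-one | COc1ccccc1C1(CS(=O)(=O)c2ccccc2)CCC(=O)O1
F10 | step 4 | racemic 4-(2-methoxyphenyl)-5-(phenylsulfonyl)pentanoic acid | COc1ccccc1C(CS(=O)(=O)c1ccccc1)CCC(=O)O
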